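The pitfall in the hunch is the charge: 24 mM of reagent against 20 mM of starting material reads as an excess, and an excess invites the picture of a flask that keeps converting.

- violet: starting material 20 mM; partner 20 mM; reagent 24 mM; the very flask that is asked about, followed so far
- flask: starting material 20 mM; partner 20.0 mM; reagent 24.0 mM; time 25 min

violet run (percent of the starting material charged)

| time / min | starting material / % | side product / % |
|---|---|---|
| 0.667 | 89.7 | 5.8 |
| 1.33 | 86.0 | 10.0 |
| 2.00 | 83.5 | 14.0 |
| 3.00 | 82.1 | 16.7 |
| 4.00 | 79.9 | 17.1 |
| 5.00 | 81.8 | 17.5 |

(scatter of a reading: 0.5 percentage points)

- a species is counted by the starting material in it: one side product counts as two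

- concentration of starting material at 25 min, in mM
- concentration of side product at 25 min, in mM

In the violet run, which is this flask followed so far, starting material reads 82.1 %, 79.9 % and 81.8 % from 3.00 min to 5.00 min and averages 81.3 % over those readings. The reckoning here holds that level to 25 min. Per unit of reagent charged, the level means a loss of 0.156 of starting material; call this the take, the starting material lost per reagent charged. The last side product reading, 17.5 %, holds nearly all of that loss, and each side product contains two starting material. So, with the whole loss counted as side product, the take gives 16.3 mM of starting material and 1.87 mM of side product.

The forecast gives 16.2 mM of starting material and 3.6 mM of side product, the latter “counted in starting-material units”, which stands higher than the reckoning here.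

The flask gives 16.2 mM of starting material and 1.85 mM of side product.

    starting material + reagent → open intermediate (k = 10.2 M⁻¹ min⁻¹)
    reagent + partner → second intermediate (k = 21.1 M⁻¹ min⁻¹)
    open intermediate + second intermediate → target (k = 14.0 M⁻¹ min⁻¹)
    2 second intermediate → homo product (k = 1.22 M⁻¹ min⁻¹)
    reagent → decomposed reagent (k = 1.79 min⁻¹)
    starting material + open intermediate → side product (k = 51.4 M⁻¹ min⁻¹)

At 25.0 min this flask holds less of its reagent, 0 %, than of its starting material, 81 %, and reagent is the limiting reagent, the first to run out. The take on 24.0 mM of reagent gives a loss of 3.75 mM of starting material, and the flask has lost 3.79 mM.

The neighbour charged with 6.0 mM of reagent, other charges held, gets from the take 19.1 mM of starting material and 0.468 mM of side product. That neighbour computes to 19.0 mM of starting material and 0.495 mM of side product.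

All runs come from a simulation on assumed constants, and the scatter is random.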